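**Conventions.** Ring A is the benzaldehyde ring, numbered here C1 (bears the ketone carbon), C2 (CHO), C3 (O-prenyl), C4 (CH3), C5 (H), C6 (OH). Ring B is the benzene ring of the 2H-chromene, with chromene locants (O1, C2, C3, C4, C4a, C5 to C8, C8a): the ketone is on C8 and the free phenol on C7. Locants inside compound names follow nomenclature rules and may differ from this convention.

**Assumption.** The target 17 is treated as the open hydroxy aldehyde of the SMILES. A possible ring-chain equilibrium between the C7 phenol of ring B and the formyl group is a property of 17 itself and does not change the route.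

## The problem

Compound 17 has no stereocentre, so the difficulty is regiochemical and steric. The ketone carbon has four ortho neighbours (C2–CHO and C6–OH on ring A, C7–OH and the pyran oxygen at C8a on ring B). Any union of two finished aryl halves at this carbon therefore joins a 2,6-disubstituted nucleophile to a 2,6-disubstituted electrophile. Ring A carries five different substituents in a fixed order and has no symmetry. It is a hydroquinone whose two oxygens must be told apart (prenyl ether at C3, free phenol at C6), with two different carbonyl carbons on the adjacent positions C1 and C2. Ring B is easier: it is a 2-acylresorcinol with a prenyl-derived pyran, and because a 2,6-dihydroxybenzoyl unit is symmetric the pyran can be fused without a regiochemical choice. The aryl prenyl ether (acid, heat), the 2,2-dimethyl-2H-chromene (acid, electrophilic oxidants) and the aldehyde beside the ketone will not survive rough treatment.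

The feature that opens the problem is in ring A. The oxygens on C3 and C6 are para, and the two carbons between them on one side, C1 and C2, carry the two carbonyl groups. Ring A is therefore a four-carbon unit C6–C5–C4(CH3)–C3 whose oxygen-bearing ends can be bridged by one oxygen (a 4-methyl-2-oxyfuran), plus a two-carbon unit C1–C2 (an alkyne bearing the aroyl group and a masked formyl group). Cycloaddition and opening of the oxygen bridge return the hydroquinone with its two oxygens already differentiated.

## Retrosynthesis

**17 to 14.** The two O–Si bonds of 16 and the O–CH2 bond of the prenyl ether are cut last. This keeps the prenyl ether out of every acidic or hot step and leaves only a fluoride desilylation after it is made. The forward steps need a precursor, 14, in which the C3 oxygen of ring A is the only free phenol, so that alkylation with 15 has one site.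

**14 to 9 and 11 (key disconnection).** The bonds C6–C1 and C3–C2 of ring A are cut, and the C3 oxygen is reconnected to C6 as a furan oxygen.
- The precursors are ynone 9, which holds ring B and the ketone already in place, and 4-methyl-2-silyloxyfuran 11, one step from a commercial butenolide.
- Against the neighbouring cut at the ketone–C1 bond, this cut never joins two hindered rings. Ring A is grown on the ketone.
- The forward reaction must have one regiochemistry: the nucleophilic furan terminus C5 must bond to the alkyne carbon β to the ketone. The ketone is the only conjugating acceptor on the alkyne because the formyl group is carried as its diethyl acetal, which secures this.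
- The cycloadduct 12 must then open at its ketal bridgehead to phenol 13. The exocyclic furan oxygen stays silylated and becomes C6–O next to the ketone, where the target has a free phenol. The ring oxygen emerges as the free C3–OH, where the prenyl group is needed. The furan oxygen must therefore carry a removable group, not the prenyl group.
- Acetal hydrolysis in the same operation gives 14.

**11 to 10.** The O–Si bond is cut. O-silylation of 4-methylfuran-2(5H)-one 10 is the standard entry to silyloxyfuran dienes.

**9 to 5 and 6.** The bond between the carbonyl carbon and the alkyne is cut, through carbinol 8 and the alkynylmagnesium bromide 7 made from 3,3-diethoxyprop-1-yne 6. Addition of a small sp nucleophile to the hindered aldehyde 5 is easy where addition of an aryl nucleophile would not be. The forward steps need a phenol protecting group on ring B that survives a Grignard reagent, MnO2, heat, dilute acid and carbonate, and leaves with fluoride, hence the triisopropylsilyl ether.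

**5 to 1 and 2.** The O–Si bond is cut to give 4, and then the pyran bonds C4a–C4 and O1–C2 of the chromene are cut. The precursors are 2,6-dihydroxybenzaldehyde 1 and prenal 2, joined through ortho-quinone methide 3 and an oxa-6π electrocyclization. Since C3 and C5 of 1 are equivalent, only the extent of annulation has to be controlled.

## Roads not taken

**Alternative 1:** the obvious cut, at the bond between the ketone carbon and ring B.
- Forward: 7-(methoxymethoxy)-2,2-dimethyl-2H-chromene A1 would be deprotonated at C8 between its two oxygens with n-BuLi and added to a fully substituted ring A aldehyde A2 to give diaryl carbinol A3, which would be oxidized and deprotected.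
- Why not: the plan moves the whole difficulty into A2, a pentasubstituted benzene that would need a long series of electrophilic substitutions and protecting-group changes on a methylhydroquinone, with a regiochemical question at each. The coupling is the tetra-ortho-substituted addition the chosen plan avoids. The final acetal removals need acid with the prenyl ether present.

**Alternative 2:** ring A from open-chain pieces by a carbene-complex benzannulation.
- Forward: the isopropenyl carbene complex (CO)5Cr=C(OCH3)C(CH3)=CH2 A4, an alkyne such as 8, and CO would give 4-methoxyphenol A5 with the correct para-oxygen pattern.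
- Why not: the regiochemistry of alkyne incorporation rests on a size difference between the two alkyne substituents, and here both are branched CH(O)-type carbons, so A5 would come with its regioisomer. The ether oxygen is fixed as OCH3 by the carbene, and changing it to the prenyl ether needs a demethylation next to an aldehyde and a chromene. The complex must be made from Cr(CO)6 in stoichiometric amount. The furan route fixes regiochemistry electronically and leaves the ether oxygen free.

**Alternative 3:** ring B carried as a saturated ring and aromatized late.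
- Forward: cyclohexane-1,3-dione would be O-acylated with ring A acid chloride A6, the enol ester rearranged under cyanide catalysis to triketone A7, A7 dehydrogenated to 2-aroylresorcinol A8, and A8 annulated with 2.
- Why not: this makes the hindered ketone bond elegantly but does nothing for ring A, which is the harder ring. A6 has a masked formyl group ortho to an acyl chloride and would collapse to a 3-alkoxyphthalide. Dehydrogenation of a 2-acylcyclohexane-1,3-dione needs iodine, mercury salts or hot palladium on carbon, none compatible with a prenyl ether or acetal. The route is also longer.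

Key step: step 6

## Route

Step 1
Reactants: 1 2,6-dihydroxybenzaldehyde; 2 3-methylbut-2-enal
Product: 4 7-hydroxy-2,2-dimethyl-2H-chromene-8-carbaldehyde, via ortho-quinone methide 3 (not isolated)
Conditions: 2 (1.1 equiv), ethylenediammonium diacetate (10 mol %), xylene, 140 °C
Reagents that add atoms: none
Why: Phenol–enal chromenylation: amine-catalysed condensation of 2 at C3 of 1 (ortho to one phenol and para to the other; C3 and C5 are equivalent) gives ortho-quinone methide 3, which closes by oxa-6π electrocyclization; limiting 2 to about one equivalent should hold back a second annulation.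

Step 2
Reactants: 4 7-hydroxy-2,2-dimethyl-2H-chromene-8-carbaldehyde
Product: 5 2,2-dimethyl-7-[(triisopropylsilyl)oxy]-2H-chromene-8-carbaldehyde
Conditions: TIPSOTf, 2,6-lutidine, CH2Cl2, 0 °C to rt
Reagents that add atoms: triisopropylsilyl trifluoromethanesulfonate (TIPSOTf), CC(C)[Si](C(C)C)(C(C)C)OS(=O)(=O)C(F)(F)F
Why: A silyl triflate with a hindered pyridine base silylates even a hydrogen-bonded phenol; the triisopropylsilyl ether is chosen to survive a Grignard reagent, MnO2, heat, dilute acid and carbonate and to leave with fluoride.

Step 3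
Reactants: 5 2,2-dimethyl-7-[(triisopropylsilyl)oxy]-2H-chromene-8-carbaldehyde; 6 3,3-diethoxyprop-1-yne
Product: 8 rac-4,4-diethoxy-1-{2,2-dimethyl-7-[(triisopropylsilyl)oxy]-2H-chromen-8-yl}but-2-yn-1-ol, via alkynylmagnesium bromide 7 (not isolated)
Conditions: 6, EtMgBr, THF, 0 °C to rt; then 5, THF, −20 to 0 °C; sat. aq NH4Cl
Reagents that add atoms: none
Why: Deprotonation of the terminal alkyne and 1,2-addition of the alkynyl Grignard reagent 7 to the aldehyde; the magnesium alkoxide is used in place of a lithium alkoxide to suppress 1,5 O-to-O silyl migration; the carbinol centre is racemic and is erased in step 4.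

Step 4
Reactants: 8 rac-4,4-diethoxy-1-{2,2-dimethyl-7-[(triisopropylsilyl)oxy]-2H-chromen-8-yl}but-2-yn-1-ol
Product: 9 4,4-diethoxy-1-{2,2-dimethyl-7-[(triisopropylsilyl)oxy]-2H-chromen-8-yl}but-2-yn-1-one
Conditions: activated MnO2 (excess), CH2Cl2, rt
Reagents that add atoms: none
Why: MnO2 oxidation of a benzylic, propargylic alcohol to the ynone under neutral conditions that leave the acetal, the silyl ether and the chromene alone.

Step 5
Reactants: 10 4-methylfuran-2(5H)-one
Product: 11 4-methyl-2-[(triisopropylsilyl)oxy]furan
Conditions: TIPSOTf, Et3N, CH2Cl2, 0 °C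
Reagents that add atoms: triisopropylsilyl trifluoromethanesulfonate (TIPSOTf), CC(C)[Si](C(C)C)(C(C)C)OS(=O)(=O)C(F)(F)F
Why: Soft enolization and O-silylation of the butenolide gives the aromatic 2-silyloxyfuran, the standard preparation of these dienes.

Step 6
Reactants: 9 4,4-diethoxy-1-{2,2-dimethyl-7-[(triisopropylsilyl)oxy]-2H-chromen-8-yl}but-2-yn-1-one; 11 4-methyl-2-[(triisopropylsilyl)oxy]furan
Product: 14 6-hydroxy-5-methyl-2-{2,2-dimethyl-7-[(triisopropylsilyl)oxy]-2H-chromene-8-carbonyl}-3-[(triisopropylsilyl)oxy]benzaldehyde, via oxanorbornadiene cycloadduct 12 (not isolated), via phenol acetal 13 (not isolated)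
Conditions: 11 (1.5 equiv), toluene, 80 °C; then 0.5 M aq HCl, THF, 0 °C to rt
Reagents that add atoms: water, O
Why: A thermal Diels–Alder reaction of the electron-rich 2-silyloxyfuran 11 with ynone 9 closes the six-membered carbocycle of ring A by forming two C–C bonds, furan C5 to the acetal-bearing alkyne carbon and furan C2 to the aroyl-bearing alkyne carbon, to give the 7-oxanorbornadiene 12. The closure is an intermolecular, strongly asynchronous [4+2] cycloaddition in which the nucleophilic terminus C5 of the vinylogous silyl ketene acetal bonds first to the carbon β to the ketone; this fixes the regiochemistry, and the ketone is the only conjugating acceptor on the alkyne because the other substituent is an acetal. The bridgehead of 12 that carries the silyloxy group is a ketal carbon, so its bond to the bridging oxygen ionizes to a silyloxy-stabilized arenium ion that loses the proton of the other bridgehead and aromatizes to phenol 13. This direction of opening differentiates the two hydroquinone oxygens: the exocyclic furan oxygen stays silylated ortho to the ketone, and the ring oxygen emerges as the free phenol between the acetal carbon and the methyl group. Dilute acid then hydrolyses the acetal, helped by the ortho phenol, to salicylaldehyde 14, so all acid treatment is over before the prenyl ether exists. The closest known reaction type is the Diels–Alder reaction of 2-silyloxy- and 2-alkoxyfurans with acetylenic esters and ketones followed by ring opening to para-oxygenated phenols. No stereocentre survives (the two bridgehead centres of racemic 12 are lost on aromatization); the selectivities needed are this regiochemistry and chemoselectivity over the chromene alkene, which is neither electron-poor nor strained and should not compete. The tetra-ortho-substituted diaryl ketone is thus never made by joining two hindered rings, since ring A is grown on a ketone already in place.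

Step 7
Reactants: 14 6-hydroxy-5-methyl-2-{2,2-dimethyl-7-[(triisopropylsilyl)oxy]-2H-chromene-8-carbonyl}-3-[(triisopropylsilyl)oxy]benzaldehyde; 15 1-bromo-3-methylbut-2-ene
Product: 16 5-methyl-6-[(3-methylbut-2-en-1-yl)oxy]-2-{2,2-dimethyl-7-[(triisopropylsilyl)oxy]-2H-chromene-8-carbonyl}-3-[(triisopropylsilyl)oxy]benzaldehyde
Conditions: 15, K2CO3, acetone (anhydrous), 45 °C
Reagents that add atoms: none
Why: Williamson etherification of the only free phenol, a salicylaldehyde-type OH acidic enough for K2CO3; the other two phenolic oxygens are silylated, so the site is unambiguous, and the mild temperature avoids aromatic Claisen rearrangement.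

Step 8
Reactants: 16 5-methyl-6-[(3-methylbut-2-en-1-yl)oxy]-2-{2,2-dimethyl-7-[(triisopropylsilyl)oxy]-2H-chromene-8-carbonyl}-3-[(triisopropylsilyl)oxy]benzaldehyde
Product: 17 3-hydroxy-2-(7-hydroxy-2,2-dimethyl-2H-chromene-8-carbonyl)-5-methyl-6-[(3-methylbut-2-en-1-yl)oxy]benzaldehyde
Conditions: Bu4NF (2.2 equiv), AcOH (2.2 equiv), THF, 0 °C
Reagents that add atoms: none
Why: Fluoride cleaves both aryl triisopropylsilyl ethers; acetic acid buffers the liberated phenoxides so that the aldehyde is not exposed to strong base; the prenyl ether and the chromene are inert to fluoride.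

## Compound list

1 | 2,6-dihydroxybenzaldehyde | O=Cc1c(O)cccc1O | starting material
2 | 3-methylbut-2-enal | CC(C)=CC=O | starting material
3 | (5Z)-2-hydroxy-5-(3-methylbut-2-en-1-ylidene)-6-oxocyclohexa-1,3-diene-1-carbaldehyde (ortho-quinone methide) | O=CC1=C(O)C=C/C(=C/C=C(C)C)C1=O | intermediate (not isolated)
4 | 7-hydroxy-2,2-dimethyl-2H-chromene-8-carbaldehyde | O=Cc1c(O)ccc2C=CC(C)(C)Oc12 | intermediate
5 | 2,2-dimethyl-7-[(triisopropylsilyl)oxy]-2H-chromene-8-carbaldehyde | O=Cc1c(O[Si](C(C)C)(C(C)C)C(C)C)ccc2C=CC(C)(C)Oc12 | intermediate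
6 | 3,3-diethoxyprop-1-yne | C#CC(OCC)OCC | starting material
7 | bromo(3,3-diethoxyprop-1-yn-1-yl)magnesium | CCOC(OCC)C#C[Mg]Br | intermediate (not isolated)
8 | rac-4,4-diethoxy-1-{2,2-dimethyl-7-[(triisopropylsilyl)oxy]-2H-chromen-8-yl}but-2-yn-1-ol (racemic) | CCOC(OCC)C#CC(O)c1c(O[Si](C(C)C)(C(C)C)C(C)C)ccc2C=CC(C)(C)Oc12 | intermediate
9 | 4,4-diethoxy-1-{2,2-dimethyl-7-[(triisopropylsilyl)oxy]-2H-chromen-8-yl}but-2-yn-1-one | CCOC(OCC)C#CC(=O)c1c(O[Si](C(C)C)(C(C)C)C(C)C)ccc2C=CC(C)(C)Oc12 | intermediate
10 | 4-methylfuran-2(5H)-one | CC1=CC(=O)OC1 | starting material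
11 | 4-methyl-2-[(triisopropylsilyl)oxy]furan | Cc1coc(O[Si](C(C)C)(C(C)C)C(C)C)c1 | intermediate
12 | rac-{3-(diethoxymethyl)-5-methyl-1-[(triisopropylsilyl)oxy]-7-oxabicyclo[2.2.1]hepta-2,5-dien-2-yl}{2,2-dimethyl-7-[(triisopropylsilyl)oxy]-2H-chromen-8-yl}methanone (racemic; bridgeheads fixed cis by the bicycle) | CCOC(OCC)C1=C(C(=O)c3c(O[Si](C(C)C)(C(C)C)C(C)C)ccc4C=CC(C)(C)Oc34)C2(O[Si](C(C)C)(C(C)C)C(C)C)C=C(C)C1O2 | intermediate (not isolated)
13 | [2-(diethoxymethyl)-3-hydroxy-4-methyl-6-[(triisopropylsilyl)oxy]phenyl]{2,2-dimethyl-7-[(triisopropylsilyl)oxy]-2H-chromen-8-yl}methanone | CCOC(OCC)c1c(O)c(C)cc(O[Si](C(C)C)(C(C)C)C(C)C)c1C(=O)c2c(O[Si](C(C)C)(C(C)C)C(C)C)ccc3C=CC(C)(C)Oc23 | intermediate (not isolated)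
14 | 6-hydroxy-5-methyl-2-{2,2-dimethyl-7-[(triisopropylsilyl)oxy]-2H-chromene-8-carbonyl}-3-[(triisopropylsilyl)oxy]benzaldehyde | O=Cc1c(O)c(C)cc(O[Si](C(C)C)(C(C)C)C(C)C)c1C(=O)c2c(O[Si](C(C)C)(C(C)C)C(C)C)ccc3C=CC(C)(C)Oc23 | intermediate
15 | 1-bromo-3-methylbut-2-ene | CC(C)=CCBr | starting material
16 | 5-methyl-6-[(3-methylbut-2-en-1-yl)oxy]-2-{2,2-dimethyl-7-[(triisopropylsilyl)oxy]-2H-chromene-8-carbonyl}-3-[(triisopropylsilyl)oxy]benzaldehyde | CC(C)=CCOc1c(C)cc(O[Si](C(C)C)(C(C)C)C(C)C)c(C(=O)c2c(O[Si](C(C)C)(C(C)C)C(C)C)ccc3C=CC(C)(C)Oc23)c1C=O | intermediate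
17 | 3-hydroxy-2-(7-hydroxy-2,2-dimethyl-2H-chromene-8-carbonyl)-5-methyl-6-[(3-methylbut-2-en-1-yl)oxy]benzaldehyde | CC(C)=CCOc1c(C)cc(O)c(C(=O)c2c(O)ccc3c2OC(C)(C)C=C3)c1C=O | target

## Step count and risks

Total: 8 steps. Longest linear sequence: 7 steps (steps 1, 2, 3, 4, 6, 7, 8). Step 5 is a one-step branch.

**Step 6 (key step).**
- What may go wrong: after the first C–C bond the second, more hindered bond (silyloxy-bearing furan C2 to the aroyl-bearing carbon) may fail to close, and silyl transfer or protonation would then end in an open-chain γ-alkenyl butenolide. Desilylation at the oxocarbenium stage would erase the differentiation of the two hydroquinone oxygens.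
- Fallback, from 9 and 10, returning at 17: an anionic, stepwise annulation. The lithium dienolate of 10 (LiN(SiMe3)2, THF, −78 °C) should add through its γ-carbon to the β-carbon of 9 (vinylogous Michael addition). The allenolate then attacks the lactone carbonyl (Dieckmann-type closure), the lactone opens, and the 4-hydroxycyclohexadienone tautomerizes to [2-(diethoxymethyl)-3,6-dihydroxy-4-methylphenyl]{2,2-dimethyl-7-[(triisopropylsilyl)oxy]-2H-chromen-8-yl}methanone F1.
- The two ring A phenols of F1 are told apart by hydrogen bonding instead of by silicon: the C6 phenol is tied to the ketone, so alkylation with 15 (K2CO3, acetone) should take the free C3 phenol and give [2-(diethoxymethyl)-6-hydroxy-4-methyl-3-[(3-methylbut-2-en-1-yl)oxy]phenyl]{2,2-dimethyl-7-[(triisopropylsilyl)oxy]-2H-chromen-8-yl}methanone F2.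
- Mild acetal hydrolysis (pyridinium p-toluenesulfonate, wet acetone) gives 3-hydroxy-5-methyl-6-[(3-methylbut-2-en-1-yl)oxy]-2-{2,2-dimethyl-7-[(triisopropylsilyl)oxy]-2H-chromene-8-carbonyl}benzaldehyde F3, and Bu4NF/AcOH gives 17.

**Step 1.**
- What may go wrong: a second annulation at C6 of 4 (ortho to the remaining phenol), and slow condensation because the formyl group deactivates the resorcinol.
- Fallback, from 1, returning at 4: mono-O-alkylation of 1 with 3-chloro-3-methylbut-1-yne (K2CO3, KI, CuI cat., acetone) to 2-hydroxy-6-[(2-methylbut-3-yn-2-yl)oxy]benzaldehyde F4. Heating F4 in xylene gives 4 by aryl propargyl Claisen rearrangement to the only free ortho position, enolization, 1,5-hydrogen shift and oxa-6π closure.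

**Step 3.**
- What may go wrong: 1,5 migration of the silyl group from the phenol oxygen to the new alkoxide, followed by loss of silanolate through an ortho-quinone methide. A phenol freed in this way would later cyclize onto the ynone.
- Fallback, from 5, returning at 9, with no alkoxide next to the silyl ether: Pinnick oxidation of 5 (NaClO2, NaH2PO4, 2-methylbut-2-ene, t-BuOH/water) to 2,2-dimethyl-7-[(triisopropylsilyl)oxy]-2H-chromene-8-carboxylic acid F5. Conversion with 1-chloro-N,N,2-trimethylprop-1-en-1-amine gives 2,2-dimethyl-7-[(triisopropylsilyl)oxy]-2H-chromene-8-carbonyl chloride F6. Acyl Sonogashira coupling of F6 with 6 (PdCl2(PPh3)2, CuI, Et3N, THF, rt) gives 9 directly.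

**Step 7.**
- What may go wrong: slow O-alkylation of a hindered, hydrogen-bonded phenol, with carbonate-induced loss of an aryl silyl group competing, so that alkylation spreads to other oxygens.
- Fallback, from 14, returning at 16: Mitsunobu etherification with 3-methylbut-2-en-1-ol (PPh3, diisopropyl azodicarboxylate, THF, 0 °C). This activates the alcohol instead of the phenol and involves no carbonate. It makes no new compound.

## Further compounds

F1 | step 6 | [2-(diethoxymethyl)-3,6-dihydroxy-4-methylphenyl]{2,2-dimethyl-7-[(triisopropylsilyl)oxy]-2H-chromen-8-yl}methanone | CCOC(OCC)c1c(O)c(C)cc(O)c1C(=O)c2c(O[Si](C(C)C)(C(C)C)C(C)C)ccc3C=CC(C)(C)Oc23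
F2 | step 6 | [2-(diethoxymethyl)-6-hydroxy-4-methyl-3-[(3-methylbut-2-en-1-yl)oxy]phenyl]{2,2-dimethyl-7-[(triisopropylsilyl)oxy]-2H-chromen-8-yl}methanone | CCOC(OCC)c1c(OCC=C(C)C)c(C)cc(O)c1C(=O)c2c(O[Si](C(C)C)(C(C)C)C(C)C)ccc3C=CC(C)(C)Oc23
F3 | step 6 | 3-hydroxy-5-methyl-6-[(3-methylbut-2-en-1-yl)oxy]-2-{2,2-dimethyl-7-[(triisopropylsilyl)oxy]-2H-chromene-8-carbonyl}benzaldehyde | O=Cc1c(OCC=C(C)C)c(C)cc(O)c1C(=O)c2c(O[Si](C(C)C)(C(C)C)C(C)C)ccc3C=CC(C)(C)Oc23
F4 | step 1 | 2-hydroxy-6-[(2-methylbut-3-yn-2-yl)oxy]benzaldehyde | O=Cc1c(O)cccc1OC(C)(C)C#C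
F5 | step 3 | 2,2-dimethyl-7-[(triisopropylsilyl)oxy]-2H-chromene-8-carboxylic acid | OC(=O)c1c(O[Si](C(C)C)(C(C)C)C(C)C)ccc2C=CC(C)(C)Oc12
F6 | step 3 | 2,2-dimethyl-7-[(triisopropylsilyl)oxy]-2H-chromene-8-carbonyl chloride | ClC(=O)c1c(O[Si](C(C)C)(C(C)C)C(C)C)ccc2C=CC(C)(C)Oc12
F0 | step 7 | none | none
A1 | alternative 1 | 7-(methoxymethoxy)-2,2-dimethyl-2H-chromene | COCOc1ccc2C=CC(C)(C)Oc2c1
A2 | alternative 1 | 2-(dimethoxymethyl)-6-(methoxymethoxy)-4-methyl-3-[(3-methylbut-2-en-1-yl)oxy]benzaldehyde | COC(OC)c1c(OCC=C(C)C)c(C)cc(OCOC)c1C=O
A3 | alternative 1 | rac-[2-(dimethoxymethyl)-6-(methoxymethoxy)-4-methyl-3-[(3-methylbut-2-en-1-yl)oxy]phenyl][7-(methoxymethoxy)-2,2-dimethyl-2H-chromen-8-yl]methanol | COC(OC)c1c(OCC=C(C)C)c(C)cc(OCOC)c1C(O)c2c(OCOC)ccc3C=CC(C)(C)Oc23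
A4 | alternative 2 | pentacarbonyl[methoxy(prop-1-en-2-yl)methylidene]chromium, (CO)5Cr=C(OCH3)C(CH3)=CH2 | COC(C(C)=C)=[Cr].[C-]#[O+].[C-]#[O+].[C-]#[O+].[C-]#[O+].[C-]#[O+]
A5 | alternative 2 | rac-3-(diethoxymethyl)-2-[{2,2-dimethyl-7-[(triisopropylsilyl)oxy]-2H-chromen-8-yl}(hydroxy)methyl]-4-methoxy-5-methylphenol | COc1c(C)cc(O)c(C(O)c2c(O[Si](C(C)C)(C(C)C)C(C)C)ccc3C=CC(C)(C)Oc23)c1C(OCC)OCC
A6 | alternative 3 | 2-(dimethoxymethyl)-6-(methoxymethoxy)-4-methyl-3-[(3-methylbut-2-en-1-yl)oxy]benzoyl chloride | COC(OC)c1c(OCC=C(C)C)c(C)cc(OCOC)c1C(Cl)=O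
A7 | alternative 3 | 2-{2-(dimethoxymethyl)-6-(methoxymethoxy)-4-methyl-3-[(3-methylbut-2-en-1-yl)oxy]benzoyl}cyclohexane-1,3-dione | COC(OC)c1c(OCC=C(C)C)c(C)cc(OCOC)c1C(=O)C2C(=O)CCCC2=O
A8 | alternative 3 | [2-(dimethoxymethyl)-6-(methoxymethoxy)-4-methyl-3-[(3-methylbut-2-en-1-yl)oxy]phenyl](2,6-dihydroxyphenyl)methanone | COC(OC)c1c(OCC=C(C)C)c(C)cc(OCOC)c1C(=O)c2c(O)cccc2O
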